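**Direct plan and its weak points**

A direct plan would start from the arene: Friedel–Crafts isobutyrylation of 2-methylphloroglucinol A1 would give the isobutyrophenone A2, which would be C-nerylated and O-prenylated to the ether A3.
The dihydrofuran ring would then be closed by a chelate-directed asymmetric epoxidation and 5-exo epoxide opening to give the dihydrobenzofuran A4.
A palladium-catalysed dearomatising shift of the O-prenyl group to C5 would give the enol A5, and O-prenylation followed by a Claisen–Cope relay would place the C7 prenyl group.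
First weakness: the epoxidation/cyclisation that sets C2 and C2′ would rest on an undemonstrated acylphenol directing mode and would have to pick one of three trisubstituted olefins and one of two phenols.
Second weakness: the dearomatising prenyl shift would have to choose C5 over C3a and one ring face, by catalyst control against a remote stereocentre, on an advanced bicycle.
Third weakness: the final thermal operation would build the acyl-bearing quaternary C7 by two [3,3] shifts at 120 °C, with a facial bias that rests only on methyl versus prenyl at C5 and no chance of correction.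

**Retrosynthetic overview of the new route**

The cyclohexenedione ring is cut at C3a–C4 and C6–C7 and is closed last, by a [3+3] annulation of C3a/C7 of an oxolane-bearing masked diketone dianion (8, as diene 20) with C4/C6 of an enantiopure 2-methyl-2-prenylmalonyl bis-electrophile (19).
The oxolane ring (O1, C2, C3, C3a, C7a) is made first, from the dianion of a prenylated 1,3-diketone and a nerol-derived epoxy iodide; C2 and C2′ come from a Sharpless epoxidation, and O1 can only end up on C7a.
C7 carries its prenyl and isobutyryl groups, and C5 its methyl and prenyl groups, before the ring exists, so there is no arene, no dearomatisation, no phenol differentiation and no late C7 prenylation.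
C5 comes from an asymmetric phase-transfer alkylation; C7 is set in the ring closure under control of C5, from a mixture of E/Z isomers, tautomers and epimers (stereoconvergent).

Key step: step 11

Assumption: the (R,R)-enantiomer of the phase-transfer catalyst is taken to give (R)-14 by analogy with other allylic bromides; if the sense of induction is the opposite, the (S,S)-enantiomer is used and nothing else changes.

**Route**

Step 1
Reactants: 1 nerol
Product: 2 [(2R,3S)-3-methyl-3-(4-methylpent-3-en-1-yl)oxiran-2-yl]methanol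
Conditions: Ti(OiPr)4 (5 mol%), D-(−)-diethyl tartrate (6 mol%), tBuOOH (1.5 equiv), 4 Å MS, CH2Cl2, −20 °C
Reagents that add atoms: tert-butyl hydroperoxide, CC(C)(C)OO
Why: Sharpless asymmetric epoxidation: the titanium tartrate binds the allylic hydroxyl, so only the 2,3-olefin reacts, and D-(−)-tartrate delivers oxygen to the face that gives the (2R,3S)-cis-epoxide, which fixes both carbons that become C2 and C2′.

Step 2
Reactants: 2 [(2R,3S)-3-methyl-3-(4-methylpent-3-en-1-yl)oxiran-2-yl]methanol
Product: 3 (2S,3S)-2-(iodomethyl)-3-methyl-3-(4-methylpent-3-en-1-yl)oxirane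
Conditions: I2, PPh3, imidazole, Et2O/MeCN, 0 °C
Reagents that add atoms: iodine, II
Why: Appel-type iodination by SN2 at the primary carbon under buffered conditions leaves both epoxide carbons untouched (the change from R to S at the CH carbon is only a change of priorities).

Step 3
Reactants: 4 5-methylhexane-2,4-dione; 5 prenyl bromide
Product: 6 5-methyl-3-(3-methylbut-2-en-1-yl)hexane-2,4-dione
Conditions: K2CO3, acetone, reflux
Reagents that add atoms: none
Why: C-alkylation of a β-diketone at its central carbon with an allylic bromide (SN2; weak base in acetone favours C over O); the new methine is enolisable and its configuration is of no consequence.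

Step 4
Reactants: 6 5-methyl-3-(3-methylbut-2-en-1-yl)hexane-2,4-dione; 3 (2S,3S)-2-(iodomethyl)-3-methyl-3-(4-methylpent-3-en-1-yl)oxirane
Product: 8 4-{(5S)-5-[(2S)-2-hydroxy-6-methylhept-5-en-2-yl]oxolan-2-ylidene}-2,7-dimethyloct-6-en-3-one (E/Z mixture), via epoxy diketone enolate 7 (not isolated)
Conditions: 6 (1.3 equiv), LiN(iPr)2 (2.6 equiv), THF, −78 → 0 °C; 3, −78 → −20 °C; LiClO4 (2 equiv), 20 → 50 °C; aq NH4Cl
Reagents that add atoms: none
Why: Dianion alkylation/cyclisation route to 2-alkylidene-tetrahydrofurans: the terminal carbon of the 1,3-diketone dianion (methyl, not the hindered isopropyl methine, is deprotonated) displaces iodide by SN2, then the adjacent enolate oxygen opens the epoxide 5-exo-tet at the CH carbon with inversion (C-closure would have to build a quaternary centre at the fully substituted C7), which forms O1–C2, gives C2 (S) and leaves C2′ (S) as the tertiary alcohol.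

Step 5
Reactants: 9 2,2,5-trimethyl-1,3-dioxane-4,6-dione; 10 tert-butanol
Product: 11 3-tert-butoxy-2-methyl-3-oxopropanoic acid (racemic)
Conditions: tBuOH, reflux
Reagents that add atoms: none
Why: Thermal alcoholysis of a 5-substituted Meldrum's acid with loss of acetone gives the malonic half-ester; the methine is racemic and enolisable.

Step 6
Reactants: 11 3-tert-butoxy-2-methyl-3-oxopropanoic acid; 12 2,2-diphenylethan-1-ol
Product: 13 1-tert-butyl 3-(2,2-diphenylethyl) 2-methylpropanedioate (racemic)
Conditions: N,N′-dicyclohexylcarbodiimide, DMAP (cat.), CH2Cl2, 0 °C → rt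
Reagents that add atoms: none
Why: Steglich esterification of the free acid with a primary alcohol; the tert-butyl ester is not touched.

Step 7
Reactants: 13 1-tert-butyl 3-(2,2-diphenylethyl) 2-methylpropanedioate; 5 prenyl bromide
Product: 14 1-tert-butyl 3-(2,2-diphenylethyl) (2R)-2-methyl-2-(3-methylbut-2-en-1-yl)propanedioate
Conditions: (R,R)-2,6-bis(3,4,5-trifluorophenyl)-3,3′,5,5′-tetrahydro-4,4′-spirobi[dinaphtho[2,1-c:1′,2′-e]azepin]-4-ium bromide (5 mol%), 50% aq KOH, toluene, −40 °C
Reagents that add atoms: none
Why: Enantioselective phase-transfer α-alkylation of an α-methylmalonate: the chiral ammonium cation shields one face of the enolate, whose two esters differ strongly in size, and SN2 at the primary allylic carbon gives the linear prenyl group; this sets the quaternary centre that becomes C5.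

Step 8
Reactants: 14 1-tert-butyl 3-(2,2-diphenylethyl) (2R)-2-methyl-2-(3-methylbut-2-en-1-yl)propanedioate
Product: 15 (2R)-2-(tert-butoxycarbonyl)-2,5-dimethylhex-4-enoic acid
Conditions: 1 M KOH, MeOH, rt; then cold 1 M HCl to pH 3
Reagents that add atoms: potassium hydroxide, [K+].[OH-]
Why: Chemoselective saponification: hydroxide cleaves the primary ester while the tert-butyl ester is inert to base; the quaternary centre cannot epimerise.

Step 9
Reactants: 15 (2R)-2-(tert-butoxycarbonyl)-2,5-dimethylhex-4-enoic acid; 16 pentafluorophenol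
Product: 17 1-tert-butyl 3-(pentafluorophenyl) (2S)-2-methyl-2-(3-methylbut-2-en-1-yl)propanedioate
Conditions: N,N′-dicyclohexylcarbodiimide, DMAP (cat.), CH2Cl2, 0 °C → rt
Reagents that add atoms: none
Why: Carbodiimide coupling to the pentafluorophenyl active ester marks this carboxyl (the future C6) for the ring closure; the descriptor changes to S only through the priorities.

Step 10
Reactants: 17 1-tert-butyl 3-(pentafluorophenyl) (2S)-2-methyl-2-(3-methylbut-2-en-1-yl)propanedioate
Product: 19 pentafluorophenyl (2R)-2-(chlorocarbonyl)-2,5-dimethylhex-4-enoate, via trimethylsilyl ester 18 (not isolated)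
Conditions: Me3SiOTf (1.5 equiv), 2,6-lutidine (2 equiv), CH2Cl2, 0 °C → rt; then (COCl)2 (2 equiv), DMF (cat.), 0 °C → rt; concentrate, take up in pentane, filter; use at once
Reagents that add atoms: oxalyl chloride, ClC(=O)C(Cl)=O
Why: Non-protic cleavage of the tert-butyl ester (silyl triflate/hindered pyridine, loss of isobutene) avoids acid-induced lactonisation onto the prenyl group, and the silyl ester is turned in situ into the acid chloride, which gives a bis-electrophile with two carbonyls of different reactivity and an untouched stereocentre.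

Step 11
Reactants: 8 4-{(5S)-5-[(2S)-2-hydroxy-6-methylhept-5-en-2-yl]oxolan-2-ylidene}-2,7-dimethyloct-6-en-3-one; 19 pentafluorophenyl (2R)-2-(chlorocarbonyl)-2,5-dimethylhex-4-enoate
Product: 23 target CNP0250451.1, via bis-silyl dienol ether 20 (not isolated), via C3a-acylated pentafluorophenyl ester 21 (not isolated), via O-silylated target 22 (not isolated)
Conditions: (a) 8, Me3SiOTf (2.3 equiv), Et3N (3 equiv), Et2O, 0 °C; separate the Et3NH·OTf layer, concentrate; (b) 19 (1.1 equiv), CH2Cl2, −78 → 0 °C; remove volatiles; (c) MgBr2·OEt2 (2.5 equiv), iPr2NEt (3 equiv), CH2Cl2, 0 °C → rt; (d) 0.5 M aq HCl, THF, 0 °C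
Reagents that add atoms: none
Why: Soft enolisation of 8 at the γ-CH2 (the only α′-hydrogen is the hindered isopropyl methine) gives the 1-silyloxy-3-alkoxy-diene 20, a masked diketone dianion, which is C-acylated at its unhindered terminal carbon C3a by the acid chloride of 19 with loss of Me3SiCl; the vinylogous β-diketone 21 is then enolised by MgBr2·OEt2/iPr2NEt and C7 attacks the pentafluorophenyl ester in a 6-(enolexo)-exo-trig Claisen-type closure, so that the whole is a [3+3] annulation that forms C3a–C4 and C6–C7 and closes the carbocycle. The closest known reaction types are the terminal C-acylation of silyloxydienes by acid chlorides, the Effenberger cyclisation of enol ethers with malonyl dichlorides, and the soft-enolisation C-acylation of ketones with pentafluorophenyl esters. Chemoselectivity follows from the leaving groups (chloride reacts first, the aryl ester only within the molecule); O-acylation cannot compete because the C7a oxygen is the ring ether and every other O- or C-closure would give a four- or eight-membered ring. C5 is carried in from 19, and C7 is created from a mixture of E/Z isomers, tautomers and C7 epimers that all pass through one planar enolate. Its configuration should be controlled by C5 in a magnesium-chelated chair-like transition state: the enolate oxygen and the C6 carbonyl oxygen share the metal on one face, the bulky aryloxide is pushed to the other face beside the C7 prenyl group, and the C5 methyl rather than the C5 prenyl takes the position next to that leaving group, which places the two prenyl groups trans (5S,7S). Chloride and pentafluorophenoxide are non-nucleophilic, so the non-enolisable triketone is not cleaved by a retro-Claisen reaction, and mild acid removes the silyl ether to give 23.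

**Compound list**

1 | nerol, (2Z)-3,7-dimethylocta-2,6-dien-1-ol | CC(C)=CCC/C(C)=C\CO | starting material
2 | [(2R,3S)-3-methyl-3-(4-methylpent-3-en-1-yl)oxiran-2-yl]methanol | OC[C@H]1O[C@@]1(C)CCC=C(C)C | intermediate
3 | (2S,3S)-2-(iodomethyl)-3-methyl-3-(4-methylpent-3-en-1-yl)oxirane | IC[C@H]1O[C@@]1(C)CCC=C(C)C | intermediate
4 | 5-methylhexane-2,4-dione | CC(=O)CC(=O)C(C)C | starting material
5 | prenyl bromide, 1-bromo-3-methylbut-2-ene | CC(C)=CCBr | starting material
6 | 5-methyl-3-(3-methylbut-2-en-1-yl)hexane-2,4-dione | CC(=O)C(CC=C(C)C)C(=O)C(C)C | intermediate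
7 | 2-methyl-4-(3-methylbut-2-en-1-yl)-7-[(2R,3S)-3-methyl-3-(4-methylpent-3-en-1-yl)oxiran-2-yl]heptane-3,5-dione (present as its lithium enolate) | CC(C)C(=O)C(CC=C(C)C)C(=O)CC[C@H]1O[C@@]1(C)CCC=C(C)C | intermediate (not isolated)
8 | 4-{(5S)-5-[(2S)-2-hydroxy-6-methylhept-5-en-2-yl]oxolan-2-ylidene}-2,7-dimethyloct-6-en-3-one (E/Z mixture) | CC(C)=CCC[C@](C)(O)[C@@H]1CCC(O1)=C(CC=C(C)C)C(=O)C(C)C | intermediate
9 | 2,2,5-trimethyl-1,3-dioxane-4,6-dione | CC1C(=O)OC(C)(C)OC1=O | starting material
10 | tert-butanol | CC(C)(C)O | starting material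
11 | 3-tert-butoxy-2-methyl-3-oxopropanoic acid (racemic) | CC(C(O)=O)C(=O)OC(C)(C)C | intermediate
12 | 2,2-diphenylethan-1-ol | OCC(c1ccccc1)c1ccccc1 | starting material
13 | 1-tert-butyl 3-(2,2-diphenylethyl) 2-methylpropanedioate (racemic) | CC(C(=O)OC(C)(C)C)C(=O)OCC(c1ccccc1)c1ccccc1 | intermediate
14 | 1-tert-butyl 3-(2,2-diphenylethyl) (2R)-2-methyl-2-(3-methylbut-2-en-1-yl)propanedioate | O=C(OCC(c1ccccc1)c1ccccc1)[C@@](C)(CC=C(C)C)C(=O)OC(C)(C)C | intermediate
15 | (2R)-2-(tert-butoxycarbonyl)-2,5-dimethylhex-4-enoic acid | OC(=O)[C@@](C)(CC=C(C)C)C(=O)OC(C)(C)C | intermediate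
16 | pentafluorophenol | Oc1c(F)c(F)c(F)c(F)c1F | starting material
17 | 1-tert-butyl 3-(pentafluorophenyl) (2S)-2-methyl-2-(3-methylbut-2-en-1-yl)propanedioate | O=C(Oc1c(F)c(F)c(F)c(F)c1F)[C@@](C)(CC=C(C)C)C(=O)OC(C)(C)C | intermediate
18 | pentafluorophenyl trimethylsilyl (2R)-2-methyl-2-(3-methylbut-2-en-1-yl)propanedioate | O=C(Oc1c(F)c(F)c(F)c(F)c1F)[C@@](C)(CC=C(C)C)C(=O)O[Si](C)(C)C | intermediate (not isolated)
19 | pentafluorophenyl (2R)-2-(chlorocarbonyl)-2,5-dimethylhex-4-enoate | O=C(Oc1c(F)c(F)c(F)c(F)c1F)[C@@](C)(CC=C(C)C)C(Cl)=O | intermediate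
20 | {[(2S)-2-{(2S)-5-[2,7-dimethyl-3-(trimethylsilyloxy)octa-3,6-dien-4-yl]-2,3-dihydrofuran-2-yl}-6-methylhept-5-en-2-yl]oxy}(trimethyl)silane (E/Z mixture) | CC(C)=CCC[C@](C)(O[Si](C)(C)C)[C@@H]1CC=C(O1)C(CC=C(C)C)=C(O[Si](C)(C)C)C(C)C | intermediate (not isolated)
21 | pentafluorophenyl (2S)-2-({(5S)-2-(2,7-dimethyl-3-oxooct-6-en-4-yl)-5-[(2S)-6-methyl-2-(trimethylsilyloxy)hept-5-en-2-yl]-4,5-dihydrofuran-3-yl}carbonyl)-2,5-dimethylhex-4-enoate (mixture of tautomers and of epimers at the oxooctenyl carbon) | CC(C)=CCC[C@](C)(O[Si](C)(C)C)[C@@H]1CC(C(=O)[C@](C)(CC=C(C)C)C(=O)Oc2c(F)c(F)c(F)c(F)c2F)=C(O1)C(CC=C(C)C)C(=O)C(C)C | intermediate (not isolated)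
22 | (2S,5S,7S)-5-methyl-5,7-bis(3-methylbut-2-en-1-yl)-2-[(2S)-6-methyl-2-(trimethylsilyloxy)hept-5-en-2-yl]-7-(2-methylpropanoyl)-2,3-dihydro-1-benzofuran-4,6(5H,7H)-dione | CC(C)=CCC[C@](C)(O[Si](C)(C)C)[C@@H]1CC2=C(O1)[C@@](CC=C(C)C)(C(=O)C(C)C)C(=O)[C@@](C)(CC=C(C)C)C2=O | intermediate (not isolated)
23 | (2S,5S,7S)-2-[(2S)-2-hydroxy-6-methylhept-5-en-2-yl]-5-methyl-5,7-bis(3-methylbut-2-en-1-yl)-7-(2-methylpropanoyl)-2,3-dihydro-1-benzofuran-4,6(5H,7H)-dione (CNP0250451.1) | CC(C)=CCC[C@](C)(O)[C@@H]1CC2=C(O1)[C@@](CC=C(C)C)(C(=O)C(C)C)C(=O)[C@@](C)(CC=C(C)C)C2=O | target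

**Step count and risks**

Total steps: 11. Longest linear sequence: 7 (steps 5 to 11).

Steps most likely to fail:

Step 11. The ring-closing C-acylation may show poor facial selectivity at C7 (open and chelated transition states competing), or the first acylation may stray from C3a to oxygen or to the hindered C7. The fallback moves the C7 prenyl group to the end, so that the ring closure creates no stereocentre and is driven by enolisation. It sets out from 4 and 3: under the conditions of step 4 they should give 1-{(5S)-5-[(2S)-2-hydroxy-6-methylhept-5-en-2-yl]oxolan-2-ylidene}-3-methylbutan-2-one F1. Annulation of F1 with 19 under the conditions of step 11 should give the enolised triketone (2S,5R)-6-hydroxy-2-[(2S)-2-hydroxy-6-methylhept-5-en-2-yl]-5-methyl-5-(3-methylbut-2-en-1-yl)-7-(2-methylpropanoyl)-2,3-dihydro-1-benzofuran-4(5H)-one F2 (the same structure as A5, here with C5 already set by 19). The first acylation must again take place at the ring CH2 terminus C3a, since attack through C7 would exchange the roles of the two carbonyls of 19. Tsuji–Trost allylation of F2 with tert-butyl 3-methylbut-2-en-1-yl carbonate and Pd(PPh3)4 in THF should then place the prenyl group on C7 (O-allylation is reversible under zerovalent palladium and funnels to the C-allylated product), on the face anti to the C5 prenyl group. The fallback comes back to the route at 23.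

Step 4. The strongly basic dianion may cause elimination or halogen–metal exchange on the epoxy iodide, or the enolate oxygen may open the hindered epoxide too slowly. The fallback closes the oxolane through O1–C7a instead of O1–C2 and uses the chiral pool. It sets out from 6 and from (S)-linalool, (3S)-3,7-dimethylocta-1,6-dien-3-ol F3. Hydroxyl-directed epoxidation of the vinyl group of F3 (VO(acac)2, tBuOOH) should give (2S)-6-methyl-2-[(2S)-oxiran-2-yl]hept-5-en-2-ol F4 after separation from its epimer. The dianion of 6 should open the lithium alkoxide of F4 at the terminal CH2 to give (8S,9S)-8,9-dihydroxy-2,9,13-trimethyl-4-(3-methylbut-2-en-1-yl)tetradec-12-ene-3,5-dione F5. Acid-catalysed cyclodehydration of F5 (pyridinium tosylate, toluene) should close the secondary hydroxyl onto the neighbouring ketone with retention at C2. The fallback comes back to the route at 8.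

Step 7. The phase-transfer alkylation may give insufficient enantioselectivity or the wrong sense of induction with the prenyl electrophile. The fallback replaces catalysis by classical resolution. It sets out from 13: alkylation with NaH and 5 in THF should give the racemic diester 1-tert-butyl 3-(2,2-diphenylethyl) 2-methyl-2-(3-methylbut-2-en-1-yl)propanedioate F6. Saponification as in step 8 should give racemic 2-(tert-butoxycarbonyl)-2,5-dimethylhex-4-enoic acid F7. Crystallisation with 1-phenylethylamine (the enantiomer that gives the less soluble salt of the R acid) should give the salt 1-phenylethan-1-aminium (2R)-2-(tert-butoxycarbonyl)-2,5-dimethylhex-4-enoate F8, and acidification sets the acid free. The fallback comes back to the route at 15.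

**Further compounds**

F1 | step 11 | 1-{(5S)-5-[(2S)-2-hydroxy-6-methylhept-5-en-2-yl]oxolan-2-ylidene}-3-methylbutan-2-one (E/Z mixture) | CC(C)=CCC[C@](C)(O)[C@@H]1CCC(O1)=CC(=O)C(C)C
F2 | step 11 | (2S,5R)-6-hydroxy-2-[(2S)-2-hydroxy-6-methylhept-5-en-2-yl]-5-methyl-5-(3-methylbut-2-en-1-yl)-7-(2-methylpropanoyl)-2,3-dihydro-1-benzofuran-4(5H)-one | CC(C)=CCC[C@](C)(O)[C@@H]1CC2=C(O1)C(C(=O)C(C)C)=C(O)[C@@](C)(CC=C(C)C)C2=O
F3 | step 4 | (S)-linalool, (3S)-3,7-dimethylocta-1,6-dien-3-ol | CC(C)=CCC[C@](C)(O)C=C
F4 | step 4 | (2S)-6-methyl-2-[(2S)-oxiran-2-yl]hept-5-en-2-ol | CC(C)=CCC[C@](C)(O)[C@@H]1CO1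
F5 | step 4 | (8S,9S)-8,9-dihydroxy-2,9,13-trimethyl-4-(3-methylbut-2-en-1-yl)tetradec-12-ene-3,5-dione | CC(C)=CCC[C@](C)(O)[C@@H](O)CCC(=O)C(CC=C(C)C)C(=O)C(C)C
F6 | step 7 | 1-tert-butyl 3-(2,2-diphenylethyl) 2-methyl-2-(3-methylbut-2-en-1-yl)propanedioate (racemic) | CC(CC=C(C)C)(C(=O)OC(C)(C)C)C(=O)OCC(c1ccccc1)c1ccccc1
F7 | step 7 | 2-(tert-butoxycarbonyl)-2,5-dimethylhex-4-enoic acid (racemic) | CC(CC=C(C)C)(C(O)=O)C(=O)OC(C)(C)C
F8 | step 7 | 1-phenylethan-1-aminium (2R)-2-(tert-butoxycarbonyl)-2,5-dimethylhex-4-enoate (configuration of the enantiopure amine not encoded in the SMILES) | CC([NH3+])c1ccccc1.[O-]C(=O)[C@@](C)(CC=C(C)C)C(=O)OC(C)(C)C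
A1 | direct plan | 2-methylbenzene-1,3,5-triol (2-methylphloroglucinol) | Cc1c(O)cc(O)cc1O
A2 | direct plan | 2-methyl-1-(2,4,6-trihydroxy-3-methylphenyl)propan-1-one | CC(C)C(=O)c1c(O)cc(O)c(C)c1O
A3 | direct plan | 1-{3-[(2Z)-3,7-dimethylocta-2,6-dien-1-yl]-2,6-dihydroxy-5-methyl-4-[(3-methylbut-2-en-1-yl)oxy]phenyl}-2-methylpropan-1-one | CC(C)C(=O)c1c(O)c(C)c(OCC=C(C)C)c(C/C=C(C)\CCC=C(C)C)c1O
A4 | direct plan | 1-{(2S)-6-hydroxy-2-[(2S)-2-hydroxy-6-methylhept-5-en-2-yl]-5-methyl-4-[(3-methylbut-2-en-1-yl)oxy]-2,3-dihydro-1-benzofuran-7-yl}-2-methylpropan-1-one | CC(C)=CCC[C@](C)(O)[C@@H]1Cc2c(O1)c(C(=O)C(C)C)c(O)c(C)c2OCC=C(C)C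
A5 | direct plan | (2S,5R)-6-hydroxy-2-[(2S)-2-hydroxy-6-methylhept-5-en-2-yl]-5-methyl-5-(3-methylbut-2-en-1-yl)-7-(2-methylpropanoyl)-2,3-dihydro-1-benzofuran-4(5H)-one | CC(C)=CCC[C@](C)(O)[C@@H]1CC2=C(O1)C(C(=O)C(C)C)=C(O)[C@@](C)(CC=C(C)C)C2=O
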